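Time comes first: is 5.0 h long against the working life of the catalyst?

| flask | starting material | partner | capture agent | free catalyst | remark | time |
|---|---|---|---|---|---|---|
| south-east | 10 mM | 10.5 mM | 0.50 mM | 27 µM | run made earlier |  |
| north-west | 10 mM | 10.5 mM | 0.50 mM | 38 µM | run made earlier |  |
| west | 10 mM | 10.5 mM | 0.50 mM | 59 µM | run made earlier |  |
| Sunday's | 10 mM | 10.5 mM | 0.500 mM | 27 µM | everything together in a closed stirred flask, run for 5.0 h | 5.0 h |
| Friday's | 10 mM (fed, over 5.00 h) | 10.5 mM | 0.500 mM | 27 µM | a stirred flask in which starting material is dosed at a steady rate over 5.00 h without added volume, worked up at 5.0 h | 5.0 h |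
| Saturday's | 10 mM | 10.5 mM (fed, over 5.00 h) | 0.500 mM | 27 µM | all but partner at the start; partner goes in evenly over 5.00 h, the run ends at 5.0 h | 5.0 h |
| Thursday's | 10 mM | 10.5 mM | 0.500 mM | 27 µM | a single well-mixed tank run continuously and read at steady state, 5.0 h in it on average |  |

| run | time / h | product / % |
|---|---|---|
| south-east | 0.200 | 1.1 |
| south-east | 0.667 | 4.4 |
| south-east | 1.00 | 6.0 |
| south-east | 1.50 | 7.4 |
| south-east | 2.50 | 9.3 |
| south-east | 3.00 | 9.3 |
| north-west | 0.417 | 5.0 |
| north-west | 1.33 | 9.4 |
| north-west | 2.00 | 12.3 |
| north-west | 3.00 | 13.8 |
| north-west | 5.00 | 14.3 |
| north-west | 6.00 | 16.2 |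
| west | 0.500 | 7.4 |
| west | 0.833 | 11.7 |
| west | 1.33 | 16.4 |
| west | 2.00 | 18.7 |
| west | 4.00 | 23.2 |
| west | 6.00 | 23.9 |

(readings scatter by 0.5 percentage points)

- the stated concentrations are those of everything mixed, before any reaction; amounts are the same in each set-up
- steps under discussion: starting material + free catalyst -> catalyst intermediate A; catalyst intermediate A -> catalyst intermediate B; partner + catalyst intermediate B -> catalyst intermediate C; catalyst intermediate C -> by-product + catalyst intermediate D; catalyst intermediate D -> free catalyst + product; catalyst intermediate A + capture agent -> trapped intermediate; partner -> decomposed reagent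
- the feed brings no volume worth counting
- the earlier runs were made in a closed, stirred flask

- the set-up with the highest amount of product at the outlet or at the end, in percent of the starting material put in ("none" if the first two lie within 2 percentage points) (Sunday's / Friday's / Saturday's / Thursday's / none)
- amount of product at the outlet or at the end, in percent of the starting material put in, Sunday's
- amount of product at the outlet or at the end, in percent of the starting material put in, Friday's
- amount of product at the outlet or at the end, in percent of the starting material put in, Saturday's
- amount of product at the outlet or at the end, in percent of the starting material put in, Thursday's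

The earlier runs flatten far short of the charge, the west run reading 23.2% and then 23.9%, and the west run, with 59 µM of free catalyst, ends higher than the north-west run, with 38 µM, at 16.2%, so we read the stop as the catalyst's. The zero of our scale is the stoichiometric case: one turnover per catalyst, which in Sunday's flask is 0.270% of the starting material. Above that zero we take a statistical picture, in which each pass round the cycle carries the same small chance of capture. We take that chance as steady, since capture agent stands at 0.500 mM against at most 59 µM of catalyst.

The west run lies 5.2 percentage points below its last reading at 2.00 h and 0.7 points below it at 4.00 h, which reads as a decay time of 0.997 h. On that reading we expect Sunday's flask to have 0.664% of its course unfinished at the end. Final product per catalyst charged reads 40.5 in the west run and 42.6 in the north-west run. The weak link is the south-east run, which stops at 3.00 h still unfinished; corrected by the decay time it reads 36.2. The mean is 39.8, our turnover capacity, the mean number of turnovers a catalyst makes before capture.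

Sunday's flask should then give 10.7%. Spending that capacity within one decay time takes about 1.08 mM h⁻¹ by our estimate, less than Friday's feed of 2.00 mM h⁻¹ and Saturday's of 2.10 mM h⁻¹, so we put both dosed flasks close to Sunday's. In Thursday's tank a catalyst stays 5.0 h on average, and averaged over the spread of stays in a well-mixed tank it uses a share of 83.4% of its capacity, which gives 8.96%. We commit to no clear winner.

The forecast, with the words “Dosing only delays turnover.”, gave 10.2%, 9.4%, 9.5% and 8.2% for Sunday's, Friday's, Saturday's and Thursday's, with best none, its dosed figures standing below our 10.7% for Sunday's.

The flasks give 10.4%, 10.3%, 10.3% and 8.65% in that order, and best is none.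

    starting material + free catalyst → catalyst intermediate A (k = 410 M⁻¹ s⁻¹)
    catalyst intermediate A → catalyst intermediate B (k = 0.0530 s⁻¹)
    partner + catalyst intermediate B → catalyst intermediate C (k = 150 M⁻¹ s⁻¹)
    catalyst intermediate C → by-product + catalyst intermediate D (k = 0.0150 s⁻¹)
    catalyst intermediate D → free catalyst + product (k = 0.0560 s⁻¹)
    catalyst intermediate A + capture agent → trapped intermediate (k = 2.80 M⁻¹ s⁻¹)
    partner → decomposed reagent (k = 5.20 × 10⁻⁵ s⁻¹)

In Sunday's flask catalyst intermediate A goes forward at 0.053 s⁻¹ and is captured at 0.00140 s⁻¹ at the charged capture agent. That is a selectivity factor of 37.9. Sunday's product comes to 38.4 turnovers per catalyst charged, beside our capacity of 39.8. With free catalyst in Sunday's flask lowered to 14.1 µM, everything else held, that capacity gives 5.63%, and the flask stands at 5.40%.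

The runs were generated by integration from invented constants; noise was put on by code.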